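Over the 4.0 min of a run at constant temperature, a single-handed partner meets two mirror-image substrates in one flask, and the products of the two hands are compared.

all flasks: left-handed substrate 0.028 M; right-handed substrate 0.028 M; time 4.0 min
- red: partner 0.0250 M
- ochre: partner 0.0300 M
- amber: partner 0.0500 M

    2 partner → self-condensation product (k1 = 0.10 M⁻¹ s⁻¹)
    partner + right-handed substrate → right-handed product (k2 = 0.0065 M⁻¹ s⁻¹)
    partner → decomposed reagent (k3 = 0.0065 s⁻¹)
    partner + left-handed substrate → left-handed product (k4 = 0.18 M⁻¹ s⁻¹)

- partner is single-handed; left-handed substrate and right-handed substrate are mirror images of each other, charged as a racemate, each of them at the stated concentration
- two of one species on the left: rate k times its square, two consumed each time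
- an excess is the difference of the two amounts in percent of their sum
- "hardly changes" means that all values lie within two and a half points (for a concentration: within two and a half percent of the largest)
- run time (red): 4.0 min
- the handed part of partner does not stay in what it makes, so the products of the two hands are mirror images too

- excess of left-handed product over right-handed product at the end for red, ochre, amber, in this order
- how the row runs (hardly changes / rises all the way / rises, then falls / falls, then rises / falls all the way)

1. The balance starts from the partner, the limiting reagent: even in the amber flask its charge is smaller than that of the two substrates together. It leaves by 4 steps, but two of them make the compared products.

2. In the red flask as charged, the step with the left-handed substrate by itself would halve the partner in 2.3 min, and the step with the right-handed substrate by itself in 63 min, which is much slower.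

3. Both substrates meet the same c(partner) at every moment, so a fall in c(partner) slows both steps by the same factor. The two times themselves change as the substrates thin, but the ratio of the two rate constants, the selectivity factor s = 27.7, stays the same through the run: ln of the fraction of left-handed substrate remaining is s times ln of the fraction of right-handed substrate remaining.

4. At the start, the excess is (s − 1)/(s + 1) = 93.0%, and it sinks as c(left-handed substrate) thins.

5. A rough reckoning by hand holds the starting share of partner going to left-handed product for the whole run: 30.1% in the red flask and 23.2% in the amber flask. The left-handed substrate then converts by 26.9% and 41.4%, and s turns these into excesses of 92.0% and 91.2%. By this reckoning the row hardly changes.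

The forecast gives 92%, 91.8% and 91.1%, so that the row hardly changes: “More partner therefore lowers the excess only slightly”.

The simulation gives 92.0%, 91.8% and 91.1%, and the row hardly changes. With s, the 73% of left-handed substrate remaining in the red flask gives 92.0%, and the 57% remaining in the amber flask gives 91.1%. The flat row rests in part on the falling level of partner, which holds back conversion. Without that fall, the red flask ends at 89.1% and the amber flask at 84.4%, a spread of 4.7 percentage points against 0.9 points in the row as run.

All constants were chosen freely; what happens was integrated by code.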